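## Structural features

The target is a single carbocycle, a cyclohex-1-ene in which C1 carries the exocyclic benzoyloxymethyl carbon C7, C2 is the vinylic CH, and C3 to C6 are four contiguous oxygen-bearing stereocentres, (3R,4S,5R,6S), with the relationships 3,4-trans, 4,5-cis and 5,6-trans. Only two of the five oxygens are acylated: the primary allylic O7 and the secondary O5, which sits between the free hydroxyls on C4 (cis) and C6 (trans). This arrangement is fragile: base can move the C5 benzoate to O4 or O6, the allylic C3–O and C7–O bonds can ionise under strong acid, and the trisubstituted alkene rules out hydrogenolysis as a last deprotection. The ring is not the hard part. The difficulty is to place one benzoate on C5 among four secondary oxygens, to set C3 relative to C4, and to bring in C7 and the C1–C2 alkene without enolising toward the alkoxy-bearing carbons. The key step exploits the fact that C4, C5 and C6 have the configuration of C2, C3 and C4 of L-rhamnose, and that C3 and C1 stand in a 1,5-relationship with C2 between them. In the 5-ulose of the sugar the aldehyde carbon is C3, the ketone carbon is C1 and the deoxy methyl is C2, so one aldol closure forms the C2–C3 bond, the six-membered ring and the C3 carbinol. Because O5 is the equatorial O3 of the cis-2,3-diol of a rhamnopyranoside, it can be given its own ether in the first step, which fixes the benzoate position before the ring exists.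

## Logic of the disconnections

18 to 17. The three benzyl–oxygen bonds at O3, O4 and O6 are cut last. Both benzoates are then already in place and no acylation has to be selective on a polyol. The forward step must be non-basic (no acyl migration) and non-reductive (the alkene stays), which points to a Lewis-acid debenzylation.

17 to 15 and 16. The two ester C–O bonds at O5 and O7 are cut together. This is possible only if 15 has exactly these two hydroxyls free, so the demand falls on the protecting-group pattern and not on the acylation.

15 to 14. The O5–naphthylmethyl bond is reformed. O5 therefore needs an ether that can be removed oxidatively while three benzyl ethers and an alkene remain.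

14 to 13. The C1–C2 alkene and the O7–H are traded for an oxirane C1–O bond and a C2–H bond. This removes the alkene and reduces the problem to a ketone homologation. The forward step must take the proton from C2 and not from C6.

13 to 11 and 12. The C1–C7 bond and the C7–O bond of the oxirane are cut, which leaves a ketone at C1 and a one-carbon ylide. The forward step must add to the carbonyl faster than it enolises it. The configuration at the spiro carbon does not matter.

11 to 9 and 10. The O3–benzyl bond is cut. The hydroxyl of 9 must be capped without forming its alkoxide, because a β-alkoxide of a ketone fragments by retro-aldol reaction.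

9 to 8. The C2–C3 bond is cut. The ring opens to a chain with the ketone at C1, its methyl as C2 and the aldehyde as C3, while the three ether stereocentres stay untouched. The forward step must form the methyl-side enol equivalent, avoid β-elimination, and deliver the hydroxyl trans to O4.

8 to 7, 7 to 6, 6 to 5. The two carbonyl groups come from the two hydroxyls of a 1,5-diol, the diol from a lactol by reduction, and the lactol from a methyl glycoside by hydrolysis. These are adjustments of oxidation level on a fixed carbon chain. The demand is that both alcohols are oxidised at the same time, so that no lactol or lactone forms between them.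

5 to 3 and 4, 3 to 1 and 2. The two O–benzyl bonds and then the O3–naphthylmethyl bond (sugar numbering) are cut, which leads to the starting materials 1, 2 and 4. The forward demand is regioselective alkylation of one oxygen of the cis-2,3-diol of 1.

## Other disconnections considered

Alternative 1: The cut is made at the C3–O and C6–O bonds, which are traced back to a peroxide bridge. The ring, C7 (as an ester carbon) and the C4/C5 diol would then come from shikimic acid A1 through the diene ester A2, which has C6=C1–C2=C3 and an acetonide on O4/O5. The forward key step is a [4+2] photo-oxygenation of A2 on the face opposite the acetonide to give the endoperoxide A3. Reduction of the O–O bond should leave O3 and O6 cis to each other and trans to O4/O5, which is the relative configuration of 18.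

- In its favour: all seven carbons, the C1–C2 alkene and C7 are present from the start, and one concerted cycloaddition with steric facial control sets both new stereocentres.
- Against it here: O4 and O5 are tied in one acetonide, so the benzoate has to be placed on one oxygen of a cis-diol late in the sequence. The diene of A2 is electron-poor and should react slowly. A3 is base-sensitive (fragmentation to a hydroxy enone) and a peroxide to be handled with care on scale.
- Comparison: on skeleton construction it is better than the chosen plan, which needs two steps (13, 14) to bring in C7 and the alkene. On stereocontrol at C3 it is also better, since a pericyclic addition anti to a fused ring is more predictable than the facial selectivity of the aldol closure. On benzoate regiochemistry it is weaker, since the chosen plan settles O5 in step 1. In step count the two are about equal on paper.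

Alternative 2: The cut is made at the C4–O and C5–O bonds, back to bromobenzene A4. The forward key step is the whole-cell oxidation of A4 by toluene dioxygenase to the cis-diene diol A5, in which the bromine sits on C6 and C1, C2 and C3 complete the diene.

- In its favour: the absolute configuration at C4 and C5 comes in one catalytic step from an achiral commodity, and the vinyl bromide polarises the diene so that its two alkenes can be told apart.
- Against it here: C1 of A5 is an unsubstituted diene carbon, so C7 must still be attached by a C–C bond formation. The bromine stands on C6, which needs oxygen, not carbon. A route through a C6 ketone would have to reduce it so that O6 ends trans to O5, against the shielding of a 4,5-acetonide. A5 dimerises and rearomatises easily, and fermentation equipment is needed unless A5 is bought. The O4/O5 pair is again undifferentiated.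
- Comparison: on the first stereocentres it is better than the chosen plan (one step against one from the chiral pool plus protection), and the enzymatic selectivity is as reliable as a chiral-pool source. On the later C–C bond at C1 and on the C6 configuration it is weaker, and the number of steps after the key step should exceed that of the chosen plan.

Alternative 3: The cut is made at the C1–C6 bond, back to the enoate aldehyde A7, which would be built from D-arabinose A6 by chain extension at its aldehyde carbon and oxidation of its primary alcohol. Sugar C2, C3 and C4 become C3, C4 and C5. The forward key step is an intramolecular Morita–Baylis–Hillman reaction: a trialkylphosphine adds to C2, the enolate carbon C1 attacks the C6 aldehyde, and loss of the phosphine gives the cyclohexene A8.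

- In its favour: one step closes the ring and delivers the C1–C2 alkene, C7 (as the ester carbon) and the C6 carbinol. After it only an ester reduction and protecting-group work remain on the skeleton.
- Against it here: the C6 hydroxyl must form trans to O5 under substrate control, which is as uncertain as C3 in the aldol closure. A7 has an epimerisable α-alkoxy aldehyde and needs its two ends made in separate operations. The acetonide on O4/O5 again leaves the benzoate position open unless the protecting groups are redesigned.
- Comparison: on step economy after ring closure it is better than the chosen plan. On stereocontrol of the new carbinol the two are equal, since both depend on a substrate-controlled carbonyl addition. In the preparation of the acyclic precursor the two are of similar length, but the chosen plan sets O5 apart more directly, because a rhamnopyranoside offers a cis-diol with one equatorial oxygen.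

Key step: step 6

Assumption: 6 is an anomeric mixture and 13 a pair of epimers at the spiro carbon; both centres are destroyed in the following step, so their configuration is left open in names and SMILES.

## Route

Step 1
Reactants: 1 methyl α-L-rhamnopyranoside; 2 2-(bromomethyl)naphthalene
Product: 3 methyl 3-O-(naphthalen-2-ylmethyl)-α-L-rhamnopyranoside
Conditions: Ph2BOCH2CH2NH2 (10 mol%), Ag2O, MeCN, 40 °C
Reagents that add atoms: 2-(bromomethyl)naphthalene, BrCc1ccc2ccccc2c1
Why: Borinic-acid-catalysed regioselective O-alkylation of a cis-1,2-diol: the catalyst binds O2/O3 as a tetracoordinate borinate, whose equatorial O3 is the most nucleophilic oxygen, so O2 and O4 stay free. No stereocentre is touched.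

Step 2
Reactants: 3 methyl 3-O-(naphthalen-2-ylmethyl)-α-L-rhamnopyranoside; 4 benzyl bromide
Product: 5 methyl 2,4-di-O-benzyl-3-O-(naphthalen-2-ylmethyl)-α-L-rhamnopyranoside
Conditions: NaH, BnBr, Bu4NI (cat.), THF, 0 °C → rt
Reagents that add atoms: benzyl bromide, BrCc1ccccc1
Why: Williamson etherification of the two remaining secondary hydroxyls. The acetal and the arylmethyl ether are inert to alkoxide.

Step 3
Reactants: 5 methyl 2,4-di-O-benzyl-3-O-(naphthalen-2-ylmethyl)-α-L-rhamnopyranoside
Product: 6 2,4-di-O-benzyl-3-O-(naphthalen-2-ylmethyl)-L-rhamnopyranose (anomeric mixture)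
Conditions: AcOH, 2 M aq. HCl, 70 °C
Reagents that add atoms: water, O
Why: Acid-catalysed hydrolysis of the glycosidic acetal through the oxocarbenium ion. A 6-deoxyglycoside hydrolyses more easily than a fully oxygenated one, which keeps the exposure of the benzyl and naphthylmethyl ethers to acid short.

Step 4
Reactants: 6 2,4-di-O-benzyl-3-O-(naphthalen-2-ylmethyl)-L-rhamnopyranose
Product: 7 2,4-di-O-benzyl-6-deoxy-3-O-(naphthalen-2-ylmethyl)-L-mannitol (rhamnose numbering)
Conditions: NaBH4, EtOH, 0 °C → rt
Reagents that add atoms: none
Why: Hydride reduction of the open-chain aldehyde that is in equilibrium with the lactol gives the 1,5-diol. The stereocentres are not involved.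

Step 5
Reactants: 7 2,4-di-O-benzyl-6-deoxy-3-O-(naphthalen-2-ylmethyl)-L-mannitol
Product: 8 2,4-di-O-benzyl-6-deoxy-3-O-(naphthalen-2-ylmethyl)-L-lyxo-hexos-5-ulose
Conditions: (COCl)2, DMSO, CH2Cl2, −78 °C; Et3N, −78 → 0 °C; used crude
Reagents that add atoms: none
Why: Double Swern oxidation: both hydroxyls are turned into alkoxysulfonium ions at −78 °C before the base is added, so the hydroxy aldehyde cannot close to a lactol and over-oxidise to a lactone. This is the established way from 1,5-alditols to 1,5-dicarbonyl sugars.

Step 6
Reactants: 8 2,4-di-O-benzyl-6-deoxy-3-O-(naphthalen-2-ylmethyl)-L-lyxo-hexos-5-ulose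
Product: 9 (2R,3S,4S,5R)-2,4-bis(benzyloxy)-5-hydroxy-3-(naphthalen-2-ylmethoxy)cyclohexan-1-one
Conditions: proline (30 mol%, antipode matched to the substrate), DMSO, rt
Reagents that add atoms: none
Why: Proline should condense with the methyl ketone to the terminal enamine, whose CH2 carbon (C2 of the target) adds to the aldehyde carbon (C3) while the carboxylic acid hydrogen-bonds the aldehyde oxygen; hydrolysis of the iminium ion then releases 9 and the catalyst. The closest known reaction type is the amine-catalysed intramolecular aldol reaction of the Hajos–Parrish kind, applied to sugar-derived 1,5-dicarbonyl compounds, which makes the same bond as a Ferrier carbocyclisation. The ring closes in the 6-(enolendo)-exo-trig mode, with both enamine carbons inside the new ring and the carbonyl oxygen outside it. The new stereocentre C3 is under substrate control: in the chair-like transition state the C5 and C6 ether groups are equatorial, the C4 benzyloxy group is axial, and the aldehyde oxygen is axial, where it can reach the carboxyl group on the enamine nitrogen and lies antiperiplanar to the C4–O dipole, so the hydroxyl is expected trans to O4 and O5 (5R in 9). Site selectivity is needed among three enolisable positions: only the methyl terminus can reach the aldehyde through a six-membered ring (the other two would close four-membered rings), and the α-branched, α-alkoxy aldehyde forms an enamine slowly. Near-neutral conditions at room temperature are chosen to limit β-elimination of the naphthylmethoxy group and epimerisation next to the two carbonyl groups. The three sugar stereocentres pass unchanged into C4, C5 and C6.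

Step 7
Reactants: 9 (2R,3S,4S,5R)-2,4-bis(benzyloxy)-5-hydroxy-3-(naphthalen-2-ylmethoxy)cyclohexan-1-one; 10 benzyl 2,2,2-trichloroacetimidate
Product: 11 (2R,3S,4S,5R)-2,4,5-tris(benzyloxy)-3-(naphthalen-2-ylmethoxy)cyclohexan-1-one
Conditions: BnOC(=NH)CCl3, TfOH (5 mol%), CH2Cl2/cyclohexane, 0 °C
Reagents that add atoms: benzyl 2,2,2-trichloroacetimidate, N=C(OCc1ccccc1)C(Cl)(Cl)Cl
Why: Acid-catalysed O-benzylation through the protonated imidate. No alkoxide is formed, so the β-hydroxy ketone is not exposed to retro-aldol cleavage or base-induced dehydration, and C3 keeps its configuration because its C–O bond is not broken.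

Step 8
Reactants: 11 (2R,3S,4S,5R)-2,4,5-tris(benzyloxy)-3-(naphthalen-2-ylmethoxy)cyclohexan-1-one; 12 trimethylsulfonium iodide
Product: 13 (4R,5S,6S,7R)-4,6,7-tris(benzyloxy)-5-(naphthalen-2-ylmethoxy)-1-oxaspiro[2.5]octane (both epimers at the spiro carbon C3)
Conditions: Me3S+ I−, n-BuLi, THF, −10 °C → 0 °C
Reagents that add atoms: trimethylsulfonium iodide, C[S+](C)C.[I-]
Why: Corey–Chaykovsky epoxidation: the sulfonium ylide adds to the ketone and the betaine closes with loss of dimethyl sulfide, which brings in C7. The face of attack is immaterial because C1 becomes trigonal in step 9.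

Step 9
Reactants: 13 (4R,5S,6S,7R)-4,6,7-tris(benzyloxy)-5-(naphthalen-2-ylmethoxy)-1-oxaspiro[2.5]octane
Product: 14 [(3R,4S,5R,6S)-3,4,6-tris(benzyloxy)-5-(naphthalen-2-ylmethoxy)cyclohex-1-en-1-yl]methanol
Conditions: 2,2,6,6-tetramethylpiperidine, n-BuLi, toluene, 0 °C; Et2AlCl; then 13, 0 °C → rt; aq. KNaC4H4O6 (potassium sodium tartrate)
Reagents that add atoms: none
Why: Base-promoted isomerisation of an epoxide to an allylic alcohol: the aluminum amide binds the oxirane oxygen and removes a syn β-hydrogen through a cyclic transition state, which breaks the C1–O bond and leaves the C7 alkoxide. The secondary C2–H is expected to be taken in preference to the tertiary, benzyloxy-bearing C6–H, and either spiro epimer has a C2–H syn to the oxygen.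

Step 10
Reactants: 14 [(3R,4S,5R,6S)-3,4,6-tris(benzyloxy)-5-(naphthalen-2-ylmethoxy)cyclohex-1-en-1-yl]methanol
Product: 15 [(3R,4R,5R,6S)-3,4,6-tris(benzyloxy)-5-hydroxycyclohex-1-en-1-yl]methanol
Conditions: DDQ, CH2Cl2/pH 7 phosphate buffer, 0 °C → rt
Reagents that add atoms: none
Why: Oxidative cleavage of the naphthylmethyl ether by hydride abstraction at its benzylic carbon and hydrolysis of the oxocarbenium ion. Benzyl ethers are oxidised much more slowly, and low temperature with buffer should spare the primary allylic alcohol. The change of the C4 descriptor from S to R is a priority effect only.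

Step 11
Reactants: 15 [(3R,4R,5R,6S)-3,4,6-tris(benzyloxy)-5-hydroxycyclohex-1-en-1-yl]methanol; 16 benzoyl chloride
Product: 17 [(3R,4S,5R,6S)-5-(benzoyloxy)-3,4,6-tris(benzyloxy)cyclohex-1-en-1-yl]methyl benzoate
Conditions: BzCl, pyridine, DMAP (cat.), CH2Cl2, 0 °C → rt
Reagents that add atoms: benzoyl chloride, O=C(Cl)c1ccccc1
Why: Nucleophilic catalysis of acyl transfer to the only two free hydroxyls, O7 and O5, so no selectivity is asked of the acylation.

Step 12
Reactants: 17 [(3R,4S,5R,6S)-5-(benzoyloxy)-3,4,6-tris(benzyloxy)cyclohex-1-en-1-yl]methyl benzoate
Product: 18 [(3R,4S,5R,6S)-5-(benzoyloxy)-3,4,6-trihydroxycyclohex-1-en-1-yl]methyl benzoate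
Conditions: BCl3, C6HMe5, CH2Cl2, −78 °C; then MeOH
Reagents that add atoms: none
Why: Lewis-acid cleavage of the three benzyl ethers, with pentamethylbenzene as a non-basic trap for the benzyl cation. Benzoates and the alkene are inert at −78 °C, and the acidic quench avoids the base-induced acyl migration to which the C5 benzoate is prone.

## Compound list

1 | methyl α-L-rhamnopyranoside (methyl 6-deoxy-α-L-mannopyranoside) | CO[C@H]1[C@H](O)[C@H](O)[C@@H](O)[C@H](C)O1 | starting material
2 | 2-(bromomethyl)naphthalene | BrCc1ccc2ccccc2c1 | starting material
3 | methyl 3-O-(naphthalen-2-ylmethyl)-α-L-rhamnopyranoside | CO[C@H]1[C@H](O)[C@H](OCc2ccc3ccccc3c2)[C@@H](O)[C@H](C)O1 | intermediate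
4 | benzyl bromide | BrCc1ccccc1 | starting material
5 | methyl 2,4-di-O-benzyl-3-O-(naphthalen-2-ylmethyl)-α-L-rhamnopyranoside | CO[C@H]1[C@H](OCc2ccccc2)[C@H](OCc2ccc3ccccc3c2)[C@@H](OCc2ccccc2)[C@H](C)O1 | intermediate
6 | 2,4-di-O-benzyl-3-O-(naphthalen-2-ylmethyl)-L-rhamnopyranose (anomeric mixture) | OC1[C@H](OCc2ccccc2)[C@H](OCc2ccc3ccccc3c2)[C@@H](OCc2ccccc2)[C@H](C)O1 | intermediate
7 | 2,4-di-O-benzyl-6-deoxy-3-O-(naphthalen-2-ylmethyl)-L-mannitol (rhamnose numbering) | OC[C@H](OCc1ccccc1)[C@H](OCc1ccc2ccccc2c1)[C@@H](OCc1ccccc1)[C@@H](O)C | intermediate
8 | 2,4-di-O-benzyl-6-deoxy-3-O-(naphthalen-2-ylmethyl)-L-lyxo-hexos-5-ulose | O=C[C@H](OCc1ccccc1)[C@H](OCc1ccc2ccccc2c1)[C@@H](OCc1ccccc1)C(C)=O | intermediate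
9 | (2R,3S,4S,5R)-2,4-bis(benzyloxy)-5-hydroxy-3-(naphthalen-2-ylmethoxy)cyclohexan-1-one | O=C1C[C@@H](O)[C@H](OCc2ccccc2)[C@H](OCc2ccc3ccccc3c2)[C@H]1OCc1ccccc1 | intermediate
10 | benzyl 2,2,2-trichloroacetimidate | N=C(OCc1ccccc1)C(Cl)(Cl)Cl | starting material
11 | (2R,3S,4S,5R)-2,4,5-tris(benzyloxy)-3-(naphthalen-2-ylmethoxy)cyclohexan-1-one | O=C1C[C@@H](OCc2ccccc2)[C@H](OCc2ccccc2)[C@H](OCc2ccc3ccccc3c2)[C@H]1OCc1ccccc1 | intermediate
12 | trimethylsulfonium iodide | C[S+](C)C.[I-] | starting material
13 | (4R,5S,6S,7R)-4,6,7-tris(benzyloxy)-5-(naphthalen-2-ylmethoxy)-1-oxaspiro[2.5]octane (both epimers at the spiro carbon C3) | C1OC12C[C@@H](OCc3ccccc3)[C@H](OCc3ccccc3)[C@H](OCc3ccc4ccccc4c3)[C@H]2OCc1ccccc1 | intermediate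
14 | [(3R,4S,5R,6S)-3,4,6-tris(benzyloxy)-5-(naphthalen-2-ylmethoxy)cyclohex-1-en-1-yl]methanol | OCC1=C[C@@H](OCc2ccccc2)[C@H](OCc2ccccc2)[C@H](OCc2ccc3ccccc3c2)[C@H]1OCc1ccccc1 | intermediate
15 | [(3R,4R,5R,6S)-3,4,6-tris(benzyloxy)-5-hydroxycyclohex-1-en-1-yl]methanol | OCC1=C[C@@H](OCc2ccccc2)[C@H](OCc2ccccc2)[C@H](O)[C@H]1OCc1ccccc1 | intermediate
16 | benzoyl chloride | O=C(Cl)c1ccccc1 | starting material
17 | [(3R,4S,5R,6S)-5-(benzoyloxy)-3,4,6-tris(benzyloxy)cyclohex-1-en-1-yl]methyl benzoate | O=C(OCC1=C[C@@H](OCc2ccccc2)[C@H](OCc2ccccc2)[C@H](OC(=O)c2ccccc2)[C@H]1OCc1ccccc1)c1ccccc1 | intermediate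
18 | [(3R,4S,5R,6S)-5-(benzoyloxy)-3,4,6-trihydroxycyclohex-1-en-1-yl]methyl benzoate | O=C(OCC1=C[C@@H](O)[C@H](O)[C@H](OC(=O)c2ccccc2)[C@H]1O)c1ccccc1 | target

## Step count and least certain steps

Total step count: 12. Longest linear sequence: 12 steps (1 to 18).

Step 6 (key step). Two processes are most likely to go wrong. The first is β-elimination of the naphthylmethoxy group, which is β to both carbonyl groups of 8 and can leave through the aldehyde enamine or an enol. The second is insufficient facial selectivity at the aldehyde, or erosion of the kinetic preference by retro-aldol equilibration, because the C3 epimer can adopt a chair with only one axial substituent. The fallback answers the selectivity problem by correcting the centre instead of relying on the transition state. It sets out from 8: the same cyclisation is run with whichever proline antipode better delivers the C3 epimer, (2R,3S,4S,5S)-2,4-bis(benzyloxy)-5-hydroxy-3-(naphthalen-2-ylmethoxy)cyclohexan-1-one F1. Mitsunobu reaction of F1 with chloroacetic acid (PPh3, diisopropyl azodicarboxylate, toluene, 0 °C) inverts C3 and gives (2R,3S,4S,5R)-2,4-bis(benzyloxy)-5-(chloroacetoxy)-3-(naphthalen-2-ylmethoxy)cyclohexan-1-one F2. The chloroacetate is removed with thiourea and NaHCO3 in EtOH under nearly neutral conditions, so that the β-acyloxy ketone is not exposed to alkoxide. The route is rejoined at 9.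

Step 9. The likely failure is poor regioselectivity of proton abstraction (C6–H instead of C2–H, leading to an enol ether), together with Lewis-acid-induced hydride shift of the oxirane to an aldehyde; both are favoured by the many ether oxygens that bind aluminum. The fallback replaces the isomerisation by opening and dehydration and sets out from 13. Benzoate (PhCO2H, PhCO2Cs, DMF, 80 °C) opens the oxirane at its CH2 terminus to [(2R,3S,4S,5R)-2,4,5-tris(benzyloxy)-1-hydroxy-3-(naphthalen-2-ylmethoxy)cyclohexyl]methyl benzoate F3. Dehydration of the tertiary alcohol (SOCl2, pyridine, CH2Cl2, 0 °C) toward the only ring CH2 gives [(3R,4S,5R,6S)-3,4,6-tris(benzyloxy)-5-(naphthalen-2-ylmethoxy)cyclohex-1-en-1-yl]methyl benzoate F4. DDQ then frees O5 to give [(3R,4R,5R,6S)-3,4,6-tris(benzyloxy)-5-hydroxycyclohex-1-en-1-yl]methyl benzoate F5, and benzoylation (BzCl, pyridine) rejoins the route at 17. This detour also runs the oxidative ether cleavage on a substrate without a free allylic alcohol.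

Step 8. The likely failure is enolisation of the α-benzyloxy ketone by the basic ylide in competition with addition, with epimerisation at C6 or E1cB loss of the C3 benzyloxy group. The fallback separates C–C bond formation from oxygen transfer and sets out from 11. Non-basic Petasis methylenation (Cp2TiMe2, toluene, 65 °C) gives (1R,2S,3R,4S)-1,2,4-tris(benzyloxy)-5-methylidene-3-(naphthalen-2-ylmethoxy)cyclohexane F6, and epoxidation of the exocyclic alkene (mCPBA, NaHCO3, CH2Cl2) rejoins the route at 13.

Step 12. The likely failure is Lewis-acid ionisation of the allylic C3–O or C7–O bond with capture by chloride, or acyl migration of the C5 benzoate during the quench. The fallback changes the mechanism from Lewis-acid cleavage to oxidation: from 17, visible-light-promoted oxidative debenzylation with DDQ in wet CH2Cl2 removes the benzyl groups as benzaldehyde under nearly neutral conditions and rejoins the route at 18. No new compound lies on this path.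

## Further compounds

F1 | step 6 | (2R,3S,4S,5S)-2,4-bis(benzyloxy)-5-hydroxy-3-(naphthalen-2-ylmethoxy)cyclohexan-1-one | O=C1C[C@H](O)[C@H](OCc2ccccc2)[C@H](OCc2ccc3ccccc3c2)[C@H]1OCc1ccccc1
F2 | step 6 | (2R,3S,4S,5R)-2,4-bis(benzyloxy)-5-(chloroacetoxy)-3-(naphthalen-2-ylmethoxy)cyclohexan-1-one | O=C1C[C@@H](OC(=O)CCl)[C@H](OCc2ccccc2)[C@H](OCc2ccc3ccccc3c2)[C@H]1OCc1ccccc1
F3 | step 9 | [(2R,3S,4S,5R)-2,4,5-tris(benzyloxy)-1-hydroxy-3-(naphthalen-2-ylmethoxy)cyclohexyl]methyl benzoate (both C1 epimers) | O=C(OCC1(O)C[C@@H](OCc2ccccc2)[C@H](OCc2ccccc2)[C@H](OCc2ccc3ccccc3c2)[C@H]1OCc1ccccc1)c1ccccc1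
F4 | step 9 | [(3R,4S,5R,6S)-3,4,6-tris(benzyloxy)-5-(naphthalen-2-ylmethoxy)cyclohex-1-en-1-yl]methyl benzoate | O=C(OCC1=C[C@@H](OCc2ccccc2)[C@H](OCc2ccccc2)[C@H](OCc2ccc3ccccc3c2)[C@H]1OCc1ccccc1)c1ccccc1
F5 | step 9 | [(3R,4R,5R,6S)-3,4,6-tris(benzyloxy)-5-hydroxycyclohex-1-en-1-yl]methyl benzoate | O=C(OCC1=C[C@@H](OCc2ccccc2)[C@H](OCc2ccccc2)[C@H](O)[C@H]1OCc1ccccc1)c1ccccc1
F6 | step 8 | (1R,2S,3R,4S)-1,2,4-tris(benzyloxy)-5-methylidene-3-(naphthalen-2-ylmethoxy)cyclohexane | C=C1C[C@@H](OCc2ccccc2)[C@H](OCc2ccccc2)[C@H](OCc2ccc3ccccc3c2)[C@H]1OCc1ccccc1
F0 | step 12 | none | none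
A1 | alternative 1 | shikimic acid, (3R,4S,5R)-3,4,5-trihydroxycyclohex-1-ene-1-carboxylic acid | O=C(O)C1=C[C@@H](O)[C@@H](O)[C@H](O)C1
A2 | alternative 1 | methyl (3R,4S)-3,4-(isopropylidenedioxy)cyclohexa-1,5-diene-1-carboxylate (shikimate numbering) | COC(=O)C1=C[C@H]2OC(C)(C)O[C@H]2C=C1
A3 | alternative 1 | acetonide-fused 2,3-dioxabicyclo[2.2.2]oct-5-ene methyl ester (C3,C6 endoperoxide) | COC(=O)C1=C[C@@H]2[C@@H]3OC(C)(C)O[C@@H]3[C@H]1OO2
A4 | alternative 2 | bromobenzene | Brc1ccccc1
A5 | alternative 2 | (1S,2S)-3-bromocyclohexa-3,5-diene-1,2-diol | BrC1=CC=C[C@H](O)[C@@H]1O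
A6 | alternative 3 | D-arabinose (open-chain form) | O=C[C@@H](O)[C@H](O)[C@H](O)CO
A7 | alternative 3 | methyl (E)-4-(tert-butyldimethylsilyloxy)-5,6-(isopropylidenedioxy)-7-oxohept-2-enoate with the C4 to C6 configuration of D-arabinose C2 to C4 | COC(=O)/C=C/[C@@H](O[Si](C)(C)C(C)(C)C)[C@@H]1OC(C)(C)O[C@@H]1C=O
A8 | alternative 3 | methyl 6-hydroxy-3-(tert-butyldimethylsilyloxy)-4,5-(isopropylidenedioxy)cyclohex-1-ene-1-carboxylate | COC(=O)C1=C[C@@H](O[Si](C)(C)C(C)(C)C)[C@@H]2OC(C)(C)O[C@@H]2[C@H]1O
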